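**Retrosynthetic overview**

1. Last disconnections: removal of fifteen silyl ethers, then the C4–O–C4 ether. The ether is made from a C4 cation of the middle unit (4β-benzylthio leaving group, AgOTf) and the all-cis 4-ol of silylated (+)-epicatechin, whose own C4–O bond is never broken.
2. The middle flavan is not taken from epicatechin. Its ring C is grown on the upper unit and closed by forming O1–C2 from a (Z)-2-cinnamylphenol (phenol-directed epoxidation, then 6-endo epoxide opening), which sets C2 and C3 (2,3-cis) in one operation. C4 is oxidised afterwards (DDQ).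
3. The Z-alkene comes from C3–C4 bond formation (aryl-alkynyl Grignard onto an o-quinone methide made from a salicylaldehyde) and Lindlar reduction. The salicylaldehyde comes from epicatechin-(4β→2)-phloroglucinol, so the C4–C8 interflavan bond exists first and 4→8 regiochemistry is fixed by which hydroxyl is left free.
4. Enabling feature: the phenolic oxygen O1 on C8a of ring A of the middle unit, flanked by C8 (upper flavanyl) and C4a, sits three carbons (C8a, C4a, C4) from the C2=C3 alkene, and C2 is benzylic to catechol ring B with an oxygen para at C4'. O1 can therefore deliver the oxidant and then open the epoxide at C2 with inversion.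
5. Ring order: the rings of the upper and third units come intact from (−)- and (+)-epicatechin, ring A of the middle unit from phloroglucinol, ring B from 3,4-dihydroxybenzaldehyde. The only ring formed is ring C of the middle unit.

Key step: step 12

Assumption: (+)-epicatechin (2S,3S) is taken as a purchasable starting material; TBS = tert-butyldimethylsilyl; α/β are used in the flavan sense (the 2-aryl group of a 2R unit is α); "upper", "middle" and "third" unit mean the C4–C8-linked, the central and the ether-linked flavan.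

**Route**

Step 1
Reactants: 1 (−)-epicatechin
Product: 2 3,5,7,3',4'-penta-O-TBS-(−)-epicatechin
Conditions: TBSCl (7 equiv), imidazole, DMAP (cat.), DMF, 50 °C
Reagents that add atoms: TBSCl `CC(C)(C)[Si](C)(C)Cl`
Why: Imidazole-mediated silylation should cap the four phenols and, on warming, the hindered 3-OH; no stereocentre is touched.

Step 2
Reactants: 2 penta-O-TBS-(−)-epicatechin
Product: 3 4β-(2-ethoxyethoxy)-penta-O-TBS-epicatechin (4-O trans to 3-OTBS)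
Conditions: DDQ (2 equiv), 2-ethoxyethanol (5 equiv), CH2Cl2, rt
Reagents that add atoms: 2-ethoxyethanol `CCOCCO`
Why: DDQ benzylic oxidation (hydride abstraction from C4–H2 activated by the 5,7-dioxygenated ring A) should give a cation that the alcohol captures anti to the axial 3-OTBS group, setting C4 as 4β.

Step 3
Reactants: 3 4β-(2-ethoxyethoxy)-penta-O-TBS-epicatechin; 4 phloroglucinol (5 equiv)
Product: 5 penta-O-TBS-epicatechin-(4β→2)-phloroglucinol
Conditions: TMSOTf (0.2 equiv), THF/CH2Cl2, −78 → −30 °C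
Reagents that add atoms: none
Why: Lewis-acid ionisation of the C4 acetal-type ether and Friedel–Crafts alkylation of the threefold-symmetric phenol (excess against double alkylation) should form the later C4–C8 bond, the arene entering anti to 3-OTBS (4β).

Step 4
Reactants: 5 penta-O-TBS-epicatechin-(4β→2)-phloroglucinol
Product: 6 2,4,6-trihydroxy-3-(penta-O-TBS-epicatechin-4β-yl)benzaldehyde
Conditions: MgCl2, Et3N, paraformaldehyde, THF, reflux
Reagents that add atoms: paraformaldehyde (formaldehyde) `C=O`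
Why: Magnesium-phenoxide-directed ortho-formylation (Casnati–Skattebøl) can only occur on the ring that carries free hydroxyls, whose two open positions are equivalent, so one aldehyde should result.

Step 5
Reactants: 6 2,4,6-trihydroxy-3-(penta-O-TBS-epicatechin-4β-yl)benzaldehyde
Product: 7 2-hydroxy-4,6-bis(TBS-oxy)-3-(penta-O-TBS-epicatechin-4β-yl)benzaldehyde (free OH between the formyl and flavanyl carbons)
Conditions: TBSCl (2.1 equiv), imidazole, CH2Cl2, 0 °C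
Reagents that add atoms: TBSCl `CC(C)(C)[Si](C)(C)Cl`
Why: Site-selective silylation should take the hydroxyl para to the formyl group and the ortho hydroxyl flanked by H, leaving the one that is both hydrogen-bonded to C=O and shielded by the flavanyl group; this free OH is the future O1.

Step 6
Reactants: 7 2-hydroxy-4,6-bis(TBS-oxy)-3-(penta-O-TBS-epicatechin-4β-yl)benzaldehyde
Product: 8 tert-butyl carbonate of phenol 7 (O-Boc salicylaldehyde)
Conditions: Boc2O (1.5 equiv), i-Pr2NEt, DMAP (0.1 equiv), THF, 0 °C → rt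
Reagents that add atoms: di-tert-butyl dicarbonate `CC(C)(C)OC(=O)OC(=O)OC(C)(C)C`
Why: DMAP-catalysed carbonate formation on the phenol installs the migrating group needed for anionic o-quinone methide generation.

Step 7
Reactants: 9 3,4-dihydroxybenzaldehyde
Product: 10 3,4-bis(TBS-oxy)benzaldehyde
Conditions: TBSCl (2.4 equiv), imidazole, DMF, rt
Reagents that add atoms: TBSCl `CC(C)(C)[Si](C)(C)Cl`
Why: Standard silylation of a catechol.

Step 8
Reactants: 10 3,4-bis(TBS-oxy)benzaldehyde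
Product: 11 4-(2,2-dibromovinyl)-1,2-bis(TBS-oxy)benzene
Conditions: CBr4, PPh3, Zn dust, CH2Cl2, rt
Reagents that add atoms: carbon tetrabromide `BrC(Br)(Br)Br`
Why: Corey–Fuchs olefination (zinc variant, no acidic phosphorus dibromide) should convert the aldehyde into the dibromoalkene.

Step 9
Reactants: 11 4-(2,2-dibromovinyl)-1,2-bis(TBS-oxy)benzene
Product: 13 4-ethynyl-1,2-bis(TBS-oxy)benzene, via lithium acetylide 12 (not isolated)
Conditions: n-BuLi (2.1 equiv), THF, −78 °C; then H2O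
Reagents that add atoms: none
Why: Second stage of the Corey–Fuchs sequence (Br/Li exchange, Fritsch–Buttenberg–Wiechell rearrangement, deprotonation) followed by protonation should give the terminal alkyne.

Step 10
Reactants: 8 O-Boc salicylaldehyde; 13 4-ethynyl-1,2-bis(TBS-oxy)benzene (3.5 equiv)
Product: 16 2-[3-(3,4-bis(TBS-oxy)phenyl)prop-2-yn-1-yl]-3,5-bis(TBS-oxy)-6-(penta-O-TBS-epicatechin-4β-yl)phenol, via lithium alkoxide 14 (not isolated), via o-quinone methide 15 (not isolated)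
Conditions: 13, EtMgBr, THF, 0 °C → rt (alkynyl Grignard); 8, LiBH(s-Bu)3 (1.0 equiv), THF, −78 °C; then the alkynylmagnesium bromide, −78 °C → rt; aq NH4Cl
Reagents that add atoms: none
Why: Anionic o-quinone methide generation from an O-Boc salicyl derivative: hydride reduces the aldehyde, the alkoxide takes over the Boc group, the phenoxide expels tert-butyl carbonate, and the alkynyl Grignard adds 1,4 to the exocyclic methylene (C3–C4 bond), returning the phenol.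

Step 11
Reactants: 16 propargyl phenol
Product: 17 (Z)-2-[3-(3,4-bis(TBS-oxy)phenyl)prop-2-en-1-yl]-3,5-bis(TBS-oxy)-6-(penta-O-TBS-epicatechin-4β-yl)phenol
Conditions: H2 (1 atm), Pd/CaCO3 poisoned with Pb(OAc)2 (Lindlar catalyst), quinoline, EtOAc, rt
Reagents that add atoms: none
Why: Lindlar semi-hydrogenation adds H2 syn and should stop at the Z-alkene, the geometry that later becomes the 2,3-cis relationship.

Step 12
Reactants: 17 (Z)-cinnamylphenol
Product: 19 penta-O-TBS-epicatechin-(4β→8)-5,7,3',4'-tetra-O-TBS-epicatechin (new ring 2R,3R; 3-OH free), via cis-epoxide 18 (not isolated)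
Conditions: VO(Oi-Pr)3 (5 mol %), chiral bis-hydroxamic acid ligand [N,N'-dihydroxy-N,N'-bis(diphenylacetyl)-trans-cyclohexane-1,2-diamine, enantiomer chosen for the 2R,3R series] (6 mol %), cumene hydroperoxide (1.2 equiv), toluene, 0 °C → rt
Reagents that add atoms: cumene hydroperoxide `CC(C)(OO)c1ccccc1`
Why: Proposed new method: the free phenol of 17 should bind the pentavalent vanadium–bis-hydroxamate complex, the coordinated alkyl peroxide transfers oxygen syn to one face of the Z-alkene to give cis-epoxide 18, and the metal-bound phenol oxygen then opens the Lewis-acid-activated epoxide at the benzylic carbon; the closest known reactions are the VO(acac)2/t-BuOOH oxidative cyclisation of 2-(alk-2-enyl)phenols to chroman-3-ols and the bis-hydroxamic-acid-controlled asymmetric epoxidation of homoallylic and bishomoallylic alcohols. The pyran ring closes by a 6-endo epoxide opening (O1–C2), expected over the 5-exo mode because C2 is benzylic to ring B with a para silyloxy group and carries the developing positive charge. C3 is set by the chiral ligand (face of oxygen transfer; the epoxide C–O bond becomes the 3-OH), and C2 by the Z geometry together with inversion in the anti opening, so that 2-aryl and 3-OH end cis (2R,3R). The step needs catalyst control of the alkene face over the remote chirality of the upper unit, an SN2-type opening (low temperature, non-ionising toluene) and chemoselectivity for the alkene over the electron-rich rings (intramolecular delivery from the only free hydroxyl). Ring-fusion regiochemistry is secured because this hydroxyl, flanked by C8 and C4a, is the only unprotected one.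

Step 13
Reactants: 19 dimer with free 3-OH
Product: 20 deca-O-TBS-epicatechin-(4β→8)-epicatechin
Conditions: TBSOTf (2 equiv), 2,6-lutidine, CH2Cl2, −20 → 0 °C
Reagents that add atoms: TBSOTf `CC(C)(C)[Si](C)(C)OS(=O)(=O)C(F)(F)F`
Why: Silyl triflate silylation should cap the hindered axial 3-OH so that it cannot compete as a nucleophile in the etherification.

Step 14
Reactants: 20 deca-O-TBS dimer
Product: 21 middle-unit 4β-(2-ethoxyethoxy) derivative of 20
Conditions: DDQ (2 equiv), 2-ethoxyethanol (5 equiv), CH2Cl2, rt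
Reagents that add atoms: 2-ethoxyethanol `CCOCCO`
Why: DDQ benzylic oxidation should select the only CH2 benzylic to a trioxygenated ring (the upper C4–H is tertiary and shielded), and the alcohol adds anti to the axial 3-OTBS, setting the new C4 as 4β.

Step 15
Reactants: 21 4β-(2-ethoxyethoxy) dimer
Product: 22 middle-unit 4β-benzylthio derivative of 20
Conditions: BnSH (3 equiv), BF3·OEt2 (0.5 equiv), CH2Cl2, −78 °C
Reagents that add atoms: benzyl mercaptan `SCc1ccccc1`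
Why: Lewis-acid exchange of the C4 ether for a thioether (thiolysis-type SN1) again proceeds anti to 3-OTBS (4β) and gives a leaving group that can be activated without acid.

Step 16
Reactants: 23 (+)-epicatechin
Product: 24 3,5,7,3',4'-penta-O-TBS-(+)-epicatechin
Conditions: TBSCl (7 equiv), imidazole, DMAP (cat.), DMF, 50 °C
Reagents that add atoms: TBSCl `CC(C)(C)[Si](C)(C)Cl`
Why: Same silylation as step 1 on the enantiomer.

Step 17
Reactants: 24 penta-O-TBS-(+)-epicatechin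
Product: 25 (2S,3S,4R)-4-hydroxy derivative of 24 (3,4-trans)
Conditions: DDQ (2 equiv), H2O (10 equiv), CH2Cl2/THF, rt
Reagents that add atoms: water `O`
Why: DDQ benzylic oxidation with water as nucleophile should give the 4-ol; attack anti to 3-OTBS gives the trans isomer, whose C4 configuration is erased in the next step.

Step 18
Reactants: 25 3,4-trans 4-ol
Product: 26 (2S,3R)-4-oxo derivative of 24 (2,3-cis flavan-4-one)
Conditions: Dess–Martin periodinane (1.5 equiv), CH2Cl2, 0 °C → rt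
Reagents that add atoms: none
Why: Dess–Martin oxidation under neutral conditions should give the aryl ketone without epimerising the C3 centre next to it.

Step 19
Reactants: 26 flavan-4-one
Product: 27 (2S,3S,4S)-4-hydroxy derivative of 24 (2,3-cis-3,4-cis)
Conditions: LiBH(s-Bu)3 (1.5 equiv), THF, −78 °C; aq NH4Cl at −78 °C
Reagents that add atoms: none
Why: Bulky hydride reduction should occur from the face opposite the axial 3-OTBS group, placing the 4-OH cis to it (all-cis); the cold quench avoids silyl migration.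

Step 20
Reactants: 22 4β-benzylthio dimer; 27 all-cis 4-ol (1.5 equiv)
Product: 28 pentadeca-O-TBS ether of the target
Conditions: AgOTf (2.5 equiv), 2,6-di-tert-butyl-4-methylpyridine (3 equiv), 4 Å molecular sieves, CH2Cl2, −40 → 0 °C, dark
Reagents that add atoms: none
Why: Silver-promoted SN1 etherification (thioglycoside-type activation) should give a C4 cation, stabilised by the 5,7-dioxygenated ring, that the 4-OH of 27 captures anti to the axial 3-OTBS (4β, 3,4-trans), while the hindered base keeps the medium non-acidic so the 3,4-cis C4–O bond of 27 and the product ether do not ionise.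

Step 21
Reactants: 28 pentadeca-O-TBS ether
Product: 29 CNP0310719.1 (target)
Conditions: TBAF (20 equiv), AcOH (20 equiv), THF, argon, 0 °C → rt; Sephadex LH-20
Reagents that add atoms: none
Why: Buffered fluoride desilylation should remove twelve aryl and three alkyl silyl ethers under near-neutral, non-reductive conditions that spare the acid- and hydrogenolysis-labile bis-benzylic ether and leave all nine stereocentres untouched.

**Compound list**

1 | (−)-epicatechin, (2R,3R) | `Oc1cc(O)c2c(c1)O[C@H](c1ccc(O)c(O)c1)[C@H](O)C2` | starting material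
2 | 3,5,7,3',4'-penta-O-TBS-(−)-epicatechin | `CC(C)(C)[Si](C)(C)Oc1cc(O[Si](C)(C)C(C)(C)C)c2c(c1)O[C@H](c1ccc(O[Si](C)(C)C(C)(C)C)c(O[Si](C)(C)C(C)(C)C)c1)[C@H](O[Si](C)(C)C(C)(C)C)C2` | intermediate
3 | 4β-(2-ethoxyethoxy)-penta-O-TBS-epicatechin | `CC(C)(C)[Si](C)(C)Oc1cc(O[Si](C)(C)C(C)(C)C)c2c(c1)O[C@H](c1ccc(O[Si](C)(C)C(C)(C)C)c(O[Si](C)(C)C(C)(C)C)c1)[C@H](O[Si](C)(C)C(C)(C)C)[C@H]2OCCOCC` | intermediate
4 | phloroglucinol | `Oc1cc(O)cc(O)c1` | starting material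
5 | penta-O-TBS-epicatechin-(4β→2)-phloroglucinol | `CC(C)(C)[Si](C)(C)Oc1cc(O[Si](C)(C)C(C)(C)C)c2c(c1)O[C@H](c1ccc(O[Si](C)(C)C(C)(C)C)c(O[Si](C)(C)C(C)(C)C)c1)[C@H](O[Si](C)(C)C(C)(C)C)[C@H]2c1c(O)cc(O)cc1O` | intermediate
6 | 2,4,6-trihydroxy-3-(penta-O-TBS-epicatechin-4β-yl)benzaldehyde | `CC(C)(C)[Si](C)(C)Oc1cc(O[Si](C)(C)C(C)(C)C)c2c(c1)O[C@H](c1ccc(O[Si](C)(C)C(C)(C)C)c(O[Si](C)(C)C(C)(C)C)c1)[C@H](O[Si](C)(C)C(C)(C)C)[C@H]2c1c(O)cc(O)c(C=O)c1O` | intermediate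
7 | 2-hydroxy-4,6-bis(TBS-oxy)-3-(penta-O-TBS-epicatechin-4β-yl)benzaldehyde | `CC(C)(C)[Si](C)(C)Oc1cc(O[Si](C)(C)C(C)(C)C)c2c(c1)O[C@H](c1ccc(O[Si](C)(C)C(C)(C)C)c(O[Si](C)(C)C(C)(C)C)c1)[C@H](O[Si](C)(C)C(C)(C)C)[C@H]2c1c(O[Si](C)(C)C(C)(C)C)cc(O[Si](C)(C)C(C)(C)C)c(C=O)c1O` | intermediate
8 | tert-butyl carbonate of 7 (O-Boc salicylaldehyde) | `CC(C)(C)[Si](C)(C)Oc1cc(O[Si](C)(C)C(C)(C)C)c2c(c1)O[C@H](c1ccc(O[Si](C)(C)C(C)(C)C)c(O[Si](C)(C)C(C)(C)C)c1)[C@H](O[Si](C)(C)C(C)(C)C)[C@H]2c1c(O[Si](C)(C)C(C)(C)C)cc(O[Si](C)(C)C(C)(C)C)c(C=O)c1OC(=O)OC(C)(C)C` | intermediate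
9 | 3,4-dihydroxybenzaldehyde | `O=Cc1ccc(O)c(O)c1` | starting material
10 | 3,4-bis(TBS-oxy)benzaldehyde | `O=Cc1ccc(O[Si](C)(C)C(C)(C)C)c(O[Si](C)(C)C(C)(C)C)c1` | intermediate
11 | 4-(2,2-dibromovinyl)-1,2-bis(TBS-oxy)benzene | `BrC(Br)=Cc1ccc(O[Si](C)(C)C(C)(C)C)c(O[Si](C)(C)C(C)(C)C)c1` | intermediate
12 | lithium [3,4-bis(TBS-oxy)phenyl]acetylide | `[Li]C#Cc1ccc(O[Si](C)(C)C(C)(C)C)c(O[Si](C)(C)C(C)(C)C)c1` | intermediate (not isolated)
13 | 4-ethynyl-1,2-bis(TBS-oxy)benzene | `C#Cc1ccc(O[Si](C)(C)C(C)(C)C)c(O[Si](C)(C)C(C)(C)C)c1` | intermediate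
14 | lithium alkoxide of the O-Boc salicyl alcohol from 8 | `CC(C)(C)[Si](C)(C)Oc1cc(O[Si](C)(C)C(C)(C)C)c2c(c1)O[C@H](c1ccc(O[Si](C)(C)C(C)(C)C)c(O[Si](C)(C)C(C)(C)C)c1)[C@H](O[Si](C)(C)C(C)(C)C)[C@H]2c1c(O[Si](C)(C)C(C)(C)C)cc(O[Si](C)(C)C(C)(C)C)c(C[O-])c1OC(=O)OC(C)(C)C.[Li+]` | intermediate (not isolated)
15 | o-quinone methide: 6-methylene-3,5-bis(TBS-oxy)-2-(penta-O-TBS-epicatechin-4β-yl)cyclohexa-2,4-dien-1-one | `CC(C)(C)[Si](C)(C)Oc1cc(O[Si](C)(C)C(C)(C)C)c2c(c1)O[C@H](c1ccc(O[Si](C)(C)C(C)(C)C)c(O[Si](C)(C)C(C)(C)C)c1)[C@H](O[Si](C)(C)C(C)(C)C)[C@H]2C1=C(O[Si](C)(C)C(C)(C)C)C=C(O[Si](C)(C)C(C)(C)C)C(=C)C1=O` | intermediate (not isolated)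
16 | 2-[3-(3,4-bis(TBS-oxy)phenyl)prop-2-yn-1-yl]-3,5-bis(TBS-oxy)-6-(penta-O-TBS-epicatechin-4β-yl)phenol | `CC(C)(C)[Si](C)(C)Oc1cc(O[Si](C)(C)C(C)(C)C)c2c(c1)O[C@H](c1ccc(O[Si](C)(C)C(C)(C)C)c(O[Si](C)(C)C(C)(C)C)c1)[C@H](O[Si](C)(C)C(C)(C)C)[C@H]2c1c(O[Si](C)(C)C(C)(C)C)cc(O[Si](C)(C)C(C)(C)C)c(CC#Cc3ccc(O[Si](C)(C)C(C)(C)C)c(O[Si](C)(C)C(C)(C)C)c3)c1O` | intermediate
17 | (Z)-2-[3-(3,4-bis(TBS-oxy)phenyl)prop-2-en-1-yl]-3,5-bis(TBS-oxy)-6-(penta-O-TBS-epicatechin-4β-yl)phenol | `CC(C)(C)[Si](C)(C)Oc1cc(O[Si](C)(C)C(C)(C)C)c2c(c1)O[C@H](c1ccc(O[Si](C)(C)C(C)(C)C)c(O[Si](C)(C)C(C)(C)C)c1)[C@H](O[Si](C)(C)C(C)(C)C)[C@H]2c1c(O[Si](C)(C)C(C)(C)C)cc(O[Si](C)(C)C(C)(C)C)c(C/C=C\c3ccc(O[Si](C)(C)C(C)(C)C)c(O[Si](C)(C)C(C)(C)C)c3)c1O` | intermediate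
18 | cis-epoxide of 17: 2-{[(2R,3S)-3-(3,4-bis(TBS-oxy)phenyl)oxiran-2-yl]methyl}phenol | `CC(C)(C)[Si](C)(C)Oc1cc(O[Si](C)(C)C(C)(C)C)c2c(c1)O[C@H](c1ccc(O[Si](C)(C)C(C)(C)C)c(O[Si](C)(C)C(C)(C)C)c1)[C@H](O[Si](C)(C)C(C)(C)C)[C@H]2c1c(O[Si](C)(C)C(C)(C)C)cc(O[Si](C)(C)C(C)(C)C)c(C[C@H]3O[C@H]3c4ccc(O[Si](C)(C)C(C)(C)C)c(O[Si](C)(C)C(C)(C)C)c4)c1O` | intermediate (not isolated)
19 | penta-O-TBS-epicatechin-(4β→8)-5,7,3',4'-tetra-O-TBS-epicatechin | `CC(C)(C)[Si](C)(C)Oc1cc(O[Si](C)(C)C(C)(C)C)c2c(c1)O[C@H](c1ccc(O[Si](C)(C)C(C)(C)C)c(O[Si](C)(C)C(C)(C)C)c1)[C@H](O[Si](C)(C)C(C)(C)C)[C@H]2c1c(O[Si](C)(C)C(C)(C)C)cc(O[Si](C)(C)C(C)(C)C)c2c1O[C@H](c1ccc(O[Si](C)(C)C(C)(C)C)c(O[Si](C)(C)C(C)(C)C)c1)[C@H](O)C2` | intermediate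
20 | deca-O-TBS-epicatechin-(4β→8)-epicatechin | `CC(C)(C)[Si](C)(C)Oc1cc(O[Si](C)(C)C(C)(C)C)c2c(c1)O[C@H](c1ccc(O[Si](C)(C)C(C)(C)C)c(O[Si](C)(C)C(C)(C)C)c1)[C@H](O[Si](C)(C)C(C)(C)C)[C@H]2c1c(O[Si](C)(C)C(C)(C)C)cc(O[Si](C)(C)C(C)(C)C)c2c1O[C@H](c1ccc(O[Si](C)(C)C(C)(C)C)c(O[Si](C)(C)C(C)(C)C)c1)[C@H](O[Si](C)(C)C(C)(C)C)C2` | intermediate
21 | middle-unit 4β-(2-ethoxyethoxy) derivative of 20 | `CC(C)(C)[Si](C)(C)Oc1cc(O[Si](C)(C)C(C)(C)C)c2c(c1)O[C@H](c1ccc(O[Si](C)(C)C(C)(C)C)c(O[Si](C)(C)C(C)(C)C)c1)[C@H](O[Si](C)(C)C(C)(C)C)[C@H]2c1c(O[Si](C)(C)C(C)(C)C)cc(O[Si](C)(C)C(C)(C)C)c2c1O[C@H](c1ccc(O[Si](C)(C)C(C)(C)C)c(O[Si](C)(C)C(C)(C)C)c1)[C@H](O[Si](C)(C)C(C)(C)C)[C@H]2OCCOCC` | intermediate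
22 | middle-unit 4β-benzylthio derivative of 20 | `CC(C)(C)[Si](C)(C)Oc1cc(O[Si](C)(C)C(C)(C)C)c2c(c1)O[C@H](c1ccc(O[Si](C)(C)C(C)(C)C)c(O[Si](C)(C)C(C)(C)C)c1)[C@H](O[Si](C)(C)C(C)(C)C)[C@H]2c1c(O[Si](C)(C)C(C)(C)C)cc(O[Si](C)(C)C(C)(C)C)c2c1O[C@H](c1ccc(O[Si](C)(C)C(C)(C)C)c(O[Si](C)(C)C(C)(C)C)c1)[C@H](O[Si](C)(C)C(C)(C)C)[C@H]2SCc1ccccc1` | intermediate
23 | (+)-epicatechin, (2S,3S) | `Oc1cc(O)c2c(c1)O[C@@H](c1ccc(O)c(O)c1)[C@@H](O)C2` | starting material
24 | 3,5,7,3',4'-penta-O-TBS-(+)-epicatechin | `CC(C)(C)[Si](C)(C)Oc1cc(O[Si](C)(C)C(C)(C)C)c2c(c1)O[C@@H](c1ccc(O[Si](C)(C)C(C)(C)C)c(O[Si](C)(C)C(C)(C)C)c1)[C@@H](O[Si](C)(C)C(C)(C)C)C2` | intermediate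
25 | (2S,3S,4R)-4-hydroxy derivative of 24 (3,4-trans) | `CC(C)(C)[Si](C)(C)Oc1cc(O[Si](C)(C)C(C)(C)C)c2c(c1)O[C@@H](c1ccc(O[Si](C)(C)C(C)(C)C)c(O[Si](C)(C)C(C)(C)C)c1)[C@@H](O[Si](C)(C)C(C)(C)C)[C@@H]2O` | intermediate
26 | (2S,3R)-4-oxo derivative of 24 | `CC(C)(C)[Si](C)(C)Oc1cc(O[Si](C)(C)C(C)(C)C)c2c(c1)O[C@@H](c1ccc(O[Si](C)(C)C(C)(C)C)c(O[Si](C)(C)C(C)(C)C)c1)[C@@H](O[Si](C)(C)C(C)(C)C)C2=O` | intermediate
27 | (2S,3S,4S)-4-hydroxy derivative of 24 (2,3-cis-3,4-cis) | `CC(C)(C)[Si](C)(C)Oc1cc(O[Si](C)(C)C(C)(C)C)c2c(c1)O[C@@H](c1ccc(O[Si](C)(C)C(C)(C)C)c(O[Si](C)(C)C(C)(C)C)c1)[C@@H](O[Si](C)(C)C(C)(C)C)[C@H]2O` | intermediate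
28 | pentadeca-O-TBS ether of the target | `CC(C)(C)[Si](C)(C)Oc1cc(O[Si](C)(C)C(C)(C)C)c2c(c1)O[C@H](c1ccc(O[Si](C)(C)C(C)(C)C)c(O[Si](C)(C)C(C)(C)C)c1)[C@H](O[Si](C)(C)C(C)(C)C)[C@H]2c1c(O[Si](C)(C)C(C)(C)C)cc(O[Si](C)(C)C(C)(C)C)c2c1O[C@H](c1ccc(O[Si](C)(C)C(C)(C)C)c(O[Si](C)(C)C(C)(C)C)c1)[C@H](O[Si](C)(C)C(C)(C)C)[C@H]2O[C@H]1c2c(O[Si](C)(C)C(C)(C)C)cc(O[Si](C)(C)C(C)(C)C)cc2O[C@@H](c2ccc(O[Si](C)(C)C(C)(C)C)c(O[Si](C)(C)C(C)(C)C)c2)[C@H]1O[Si](C)(C)C(C)(C)C` | intermediate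
29 | CNP0310719.1: epicatechin-(4β→8)-epicatechin 4β-O-linked to C4 of a (2S,3S,4S)-flavan-3,4-diol unit | `Oc1cc(O)c2c(c1)O[C@H](c1ccc(O)c(O)c1)[C@H](O)[C@H]2c1c(O)cc(O)c2c1O[C@H](c1ccc(O)c(O)c1)[C@H](O)[C@H]2O[C@H]1c2c(O)cc(O)cc2O[C@@H](c2ccc(O)c(O)c2)[C@H]1O` | target

**Step count and risks**

Total steps: 21. Longest linear sequence: 14 steps (1–6, 10–15, 20, 21).

Steps most likely to fail:

1. Step 12 (proposed new method). The hindered phenol may bind the vanadium complex poorly, so that the alkene face is chosen badly. The metal peroxide may oxidise the electron-rich ring instead of the alkene. Partial ionisation at C2 during opening would erode the cis relationship. The fallback sets out from 17 and uses reagent control on a masked phenol. Acetylation (Ac2O, pyridine, DMAP) should give the aryl acetate F1. Jacobsen–Katsuki epoxidation of this cis-disubstituted aryl alkene (chiral Mn(salen)Cl, buffered NaOCl, 4-phenylpyridine N-oxide, CH2Cl2, 0 °C) should give the cis-epoxide acetate F2. Hydrazine hydrate in THF/MeOH at 0 °C removes the acetate to free phenol epoxide 18, which is closed with pyridinium p-toluenesulfonate in CH2Cl2 at −20 °C. The fallback returns to the route at 19.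

2. Step 20. The doubly hindered cation may lose a proton to give a flav-3-ene faster than the hindered secondary alcohol captures it, or traces of acid may ionise the alcohol partner. The fallback sets out from 20 and avoids any promoter. DDQ/H2O oxidation should give the middle-unit 4β-alcohol F3. Cl3CCN with catalytic DBU gives the trichloroacetimidate F4. This electron-rich benzylic imidate should etherify 27 on standing in toluene at rt to 40 °C without catalyst (thermal trichloroacetimidate etherification, neutral amide as leaving group). The fallback returns to the route at 28.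

3. Step 5. Silylation may not discriminate cleanly between the two hydroxyls ortho to the formyl group, leaving the wrong oxygen free and so the wrong ring fusion later. The fallback sets out from 5 and differentiates the hydroxyls before the aldehyde is present. TBSCl (1.0 equiv, imidazole, CH2Cl2, −20 °C) should silylate only the unflanked hydroxyl para to the flavanyl group, giving the mono-silyl ether F5. Casnati–Skattebøl formylation of this symmetric resorcinol gives the single aldehyde F6. One further equivalent of TBSCl then takes the hydroxyl that is not hydrogen-bonded to the formyl group. The fallback returns to the route at 7.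

**Further compounds**

F1 | step 12 | aryl acetate of 17 | `CC(C)(C)[Si](C)(C)Oc1cc(O[Si](C)(C)C(C)(C)C)c2c(c1)O[C@H](c1ccc(O[Si](C)(C)C(C)(C)C)c(O[Si](C)(C)C(C)(C)C)c1)[C@H](O[Si](C)(C)C(C)(C)C)[C@H]2c1c(O[Si](C)(C)C(C)(C)C)cc(O[Si](C)(C)C(C)(C)C)c(C/C=C\c3ccc(O[Si](C)(C)C(C)(C)C)c(O[Si](C)(C)C(C)(C)C)c3)c1OC(C)=O`
F2 | step 12 | cis-epoxide of aryl acetate F1 (same epoxide configuration as 18) | `CC(C)(C)[Si](C)(C)Oc1cc(O[Si](C)(C)C(C)(C)C)c2c(c1)O[C@H](c1ccc(O[Si](C)(C)C(C)(C)C)c(O[Si](C)(C)C(C)(C)C)c1)[C@H](O[Si](C)(C)C(C)(C)C)[C@H]2c1c(O[Si](C)(C)C(C)(C)C)cc(O[Si](C)(C)C(C)(C)C)c(C[C@H]3O[C@H]3c4ccc(O[Si](C)(C)C(C)(C)C)c(O[Si](C)(C)C(C)(C)C)c4)c1OC(C)=O`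
F3 | step 20 | middle-unit 4β-hydroxy derivative of 20 | `CC(C)(C)[Si](C)(C)Oc1cc(O[Si](C)(C)C(C)(C)C)c2c(c1)O[C@H](c1ccc(O[Si](C)(C)C(C)(C)C)c(O[Si](C)(C)C(C)(C)C)c1)[C@H](O[Si](C)(C)C(C)(C)C)[C@H]2c1c(O[Si](C)(C)C(C)(C)C)cc(O[Si](C)(C)C(C)(C)C)c2c1O[C@H](c1ccc(O[Si](C)(C)C(C)(C)C)c(O[Si](C)(C)C(C)(C)C)c1)[C@H](O[Si](C)(C)C(C)(C)C)[C@H]2O`
F4 | step 20 | middle-unit 4β-O-trichloroacetimidate of F3 | `CC(C)(C)[Si](C)(C)Oc1cc(O[Si](C)(C)C(C)(C)C)c2c(c1)O[C@H](c1ccc(O[Si](C)(C)C(C)(C)C)c(O[Si](C)(C)C(C)(C)C)c1)[C@H](O[Si](C)(C)C(C)(C)C)[C@H]2c1c(O[Si](C)(C)C(C)(C)C)cc(O[Si](C)(C)C(C)(C)C)c2c1O[C@H](c1ccc(O[Si](C)(C)C(C)(C)C)c(O[Si](C)(C)C(C)(C)C)c1)[C@H](O[Si](C)(C)C(C)(C)C)[C@H]2OC(=N)C(Cl)(Cl)Cl`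
F5 | step 5 | mono-TBS ether of 5 (silyl on the hydroxyl para to the flavanyl group) | `CC(C)(C)[Si](C)(C)Oc1cc(O[Si](C)(C)C(C)(C)C)c2c(c1)O[C@H](c1ccc(O[Si](C)(C)C(C)(C)C)c(O[Si](C)(C)C(C)(C)C)c1)[C@H](O[Si](C)(C)C(C)(C)C)[C@H]2c1c(O)cc(O[Si](C)(C)C(C)(C)C)cc1O`
F6 | step 5 | 2,4-dihydroxy-6-(TBS-oxy)-3-(penta-O-TBS-epicatechin-4β-yl)benzaldehyde | `CC(C)(C)[Si](C)(C)Oc1cc(O[Si](C)(C)C(C)(C)C)c2c(c1)O[C@H](c1ccc(O[Si](C)(C)C(C)(C)C)c(O[Si](C)(C)C(C)(C)C)c1)[C@H](O[Si](C)(C)C(C)(C)C)[C@H]2c1c(O)cc(O[Si](C)(C)C(C)(C)C)c(C=O)c1O`
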